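**Retrosynthetic overview**

1. The target is ring A (a dearomatised acylphloroglucinol: C1 carbonyl, C2 butanoyl, C3–OH, C4 quaternary with methyl and prenyl, C5–OH, C6 arylmethyl) bridged by CH2 to ring B (aspidinol). The last bond made is C4–prenyl, by Pd-catalysed enantioselective dearomative prenylation of the fully aromatic bis-phloroglucinol; this sets the only stereocentre.
2. Before that, the C2–butanoyl bond is made by Houben–Hoesch acylation of the single free carbon of ring A.
3. Key disconnection: ring A is cut into a ketone (C4–C5–C6, the side chain on ring B) and a malonyl unit (C1–C2–C3). Forward, C1–C6 and C3–C4 are made in one [3+3] Effenberger-type annulation of a silyl enol ether with malonyl dichloride.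
4. Enabling feature: ring A is a masked cyclohexane-1,3,5-trione. Carbonyl-level C1, C3, C5 alternate with nucleophilic C2, C4, C6, so C5 with its two α-carbons C4 and C6 is a ketone bis-nucleophile and C1–C2–C3 is a malonyl bis-electrophile. Ring B supplies that ketone by conjugate addition of its one free ring carbon to ethyl vinyl ketone.
5. Ring order: ring B is bought complete (aspidinol); ring A is closed in step 3 as an arene and dearomatised in step 5.

Key step: step 3

Remark: aspidinol (compound 1) is taken as a purchasable building block, and ring A of the target is treated as the enol tautomer of the given SMILES, in which the stereocentre is (4R).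

**Route**

Step 1
Reactants: 1 aspidinol [1-(2,6-dihydroxy-4-methoxy-3-methylphenyl)butan-1-one]; 2 pent-1-en-3-one (ethyl vinyl ketone)
Product: 3 1-(3-butanoyl-2,4-dihydroxy-6-methoxy-5-methylphenyl)pentan-3-one
Conditions: 2 (1.5 equiv), Et3N (0.5 equiv), MeOH–H2O (1:1), 40 °C
Reagents that add atoms: none
Why: Base-mediated conjugate (Michael) addition of the phenolate of 1 through its only unsubstituted ring carbon, which lies ortho and para to the two free hydroxyls, to enone 2; addition through oxygen is reversible and should drain into the C–C adduct.

Step 2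
Reactants: 3 1-(3-butanoyl-2,4-dihydroxy-6-methoxy-5-methylphenyl)pentan-3-one
Product: 4 1-{2,6-bis[(tert-butyldimethylsilyl)oxy]-3-{3-[(tert-butyldimethylsilyl)oxy]pent-3-en-1-yl}-4-methoxy-5-methylphenyl}butan-1-one (used as the mixture of positional and E/Z enol ether isomers)
Conditions: TBSOTf (3.3 equiv), Et3N (4 equiv), CH2Cl2, −78 → 0 °C
Reagents that add atoms: tert-butyldimethylsilyl trifluoromethanesulfonate (TBSOTf), CC(C)(C)[Si](C)(C)OS(=O)(=O)C(F)(F)F
Why: Soft enolisation with a silyl triflate and an amine should convert the unhindered dialkyl ketone into its TBS enol ether and cap both phenols in the same operation, while the butanoyl ketone of ring B, wedged between two ortho silyloxy groups, should stay untouched at this stoichiometry; the enol ether isomers need no separation because step 3 acylates both α-carbons.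

Step 3
Reactants: 4 tris-silylated enol ether (isomer mixture); 5 propanedioyl dichloride (malonyl dichloride)
Product: 8 1-{2,6-dihydroxy-4-methoxy-3-methyl-5-[(2,4,6-trihydroxy-3-methylphenyl)methyl]phenyl}butan-1-one, via acyl chloride 6 (not isolated), via tris-silyl ether 7 (not isolated)
Conditions: 5 (1.2 equiv), Et2O, −20 °C → rt; then Bu4NF, AcOH, THF, 0 °C
Reagents that add atoms: none
Why: Effenberger-type α,α′-annulation of a ketone enol ether with malonyl dichloride: one COCl C-acylates the silyl enol ether (first C–C bond, intermediate 6), the liberated HCl shifts the silyl enol ether into cross-conjugation on the other α-carbon, and this carbon attacks the second COCl, so that C1–C6 and C3–C4 of ring A are both made in the one operation. Ring A closes in a 6-(enolendo)-exo-trig acyl substitution with chloride as leaving group, and loss of HCl and enolisation should give the benzene-1,3,5-triol mono-silyl ether 7, aromatisation making the sequence irreversible. The closest known reaction type is the same annulation of cyclohexanone enol ethers to bicyclo[3.3.1]nonane-2,4,9-triones, in which even bridgehead quaternary carbons are made by this C-acylation. No stereocentre is formed here: C4 is still a planar, methyl-bearing arene carbon and becomes stereogenic only in step 5. The step needs ring closure through carbon and not through oxygen (lactonisation), which is secured by keeping the ketone oxygen blocked as its robust TBS ether until both bonds exist; regiochemistry is no issue because either enol ether isomer of 4 ends with both α-carbons acylated. Ring B cannot compete, as it has no free ring carbon, no enol ether and silylated phenols, and buffered fluoride then frees all five hydroxyls without the strong alkali that scrambles diarylmethane bridges.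

Step 4
Reactants: 8 1-{2,6-dihydroxy-4-methoxy-3-methyl-5-[(2,4,6-trihydroxy-3-methylphenyl)methyl]phenyl}butan-1-one; 9 butanenitrile
Product: 11 1-{3-[(3-butanoyl-2,4-dihydroxy-6-methoxy-5-methylphenyl)methyl]-2,4,6-trihydroxy-5-methylphenyl}butan-1-one, via ketiminium chloride 10 (not isolated)
Conditions: 9 (3 equiv), ZnCl2, HCl (g), Et2O, 0 °C; then H2O, 60 °C
Reagents that add atoms: water, O
Why: Houben–Hoesch acylation: the nitrilium species from 9, ZnCl2 and HCl should attack the only unsubstituted ring carbon in the molecule (C2 of ring A, between two hydroxyls; ring B is fully substituted), and the ketiminium chloride 10 is hydrolysed on warming with water; the nitrile route acylates carbon and not oxygen.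

Step 5
Reactants: 11 1-{3-[(3-butanoyl-2,4-dihydroxy-6-methoxy-5-methylphenyl)methyl]-2,4,6-trihydroxy-5-methylphenyl}butan-1-one; 12 3-methylbut-2-en-1-yl acetate (prenyl acetate)
Product: 13 (4R)-2-butanoyl-6-[(3-butanoyl-2,4-dihydroxy-6-methoxy-5-methylphenyl)methyl]-3,5-dihydroxy-4-methyl-4-(3-methylbut-2-en-1-yl)cyclohexa-2,5-dien-1-one (CNP0219644.1)
Conditions: 12 (1.1 equiv), Pd2(dba)3·CHCl3 (2.5 mol %), DACH-phenyl Trost ligand, N,N′-(trans-cyclohexane-1,2-diyl)bis[2-(diphenylphosphanyl)benzamide] (7.5 mol %, the enantiomer that gives 4R), Et3N (1.0 equiv), CH2Cl2, 0 °C → rt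
Reagents that add atoms: none
Why: Tsuji–Trost asymmetric allylic alkylation with dearomatisation of a phenoxide: zerovalent palladium ionises 12 to the 1,1-dimethylallyl complex, which should be attacked at its CH2 terminus by C4 of ring A (O5, para to the butanoyl group, is the most acidic hydroxyl of 11, C4 is the less hindered of its two ortho carbons, and O-prenyl ethers re-ionise under the catalyst), while the chiral pocket of the ligand distinguishes the two faces of planar ring A, whose flanks differ (chelated C3–OH/butanoyl side against C5–O/arylmethyl side), so that the quaternary, non-enolisable stereocentre is set under catalyst control in the last step; the ligand antipode that furnishes 13 is the one used, the sense of induction to be confirmed on the first run, and both antipodes are sold.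

**Compound list**

1 | aspidinol, 1-(2,6-dihydroxy-4-methoxy-3-methylphenyl)butan-1-one | CCCC(=O)c1c(O)cc(OC)c(C)c1O | starting material
2 | pent-1-en-3-one (ethyl vinyl ketone) | CCC(=O)C=C | starting material
3 | 1-(3-butanoyl-2,4-dihydroxy-6-methoxy-5-methylphenyl)pentan-3-one | CCC(=O)CCc1c(O)c(C(=O)CCC)c(O)c(C)c1OC | intermediate
4 | 1-{2,6-bis[(tert-butyldimethylsilyl)oxy]-3-{3-[(tert-butyldimethylsilyl)oxy]pent-3-en-1-yl}-4-methoxy-5-methylphenyl}butan-1-one (mixture with the pent-2-en-1-yl positional isomer, E/Z) | CC=C(O[Si](C)(C)C(C)(C)C)CCc1c(O[Si](C)(C)C(C)(C)C)c(C(=O)CCC)c(O[Si](C)(C)C(C)(C)C)c(C)c1OC | intermediate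
5 | propanedioyl dichloride (malonyl dichloride) | O=C(Cl)CC(=O)Cl | starting material
6 | 7-{2,4-bis[(tert-butyldimethylsilyl)oxy]-3-butanoyl-6-methoxy-5-methylphenyl}-5-[(tert-butyldimethylsilyl)oxy]-4-methyl-3-oxohept-4-enoyl chloride | O=C(Cl)CC(=O)C(C)=C(O[Si](C)(C)C(C)(C)C)CCc1c(O[Si](C)(C)C(C)(C)C)c(C(=O)CCC)c(O[Si](C)(C)C(C)(C)C)c(C)c1OC | intermediate
7 | 1-{2,6-bis[(tert-butyldimethylsilyl)oxy]-3-({2-[(tert-butyldimethylsilyl)oxy]-4,6-dihydroxy-3-methylphenyl}methyl)-4-methoxy-5-methylphenyl}butan-1-one | CCCC(=O)c1c(O[Si](C)(C)C(C)(C)C)c(C)c(OC)c(Cc2c(O)cc(O)c(C)c2O[Si](C)(C)C(C)(C)C)c1O[Si](C)(C)C(C)(C)C | intermediate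
8 | 1-{2,6-dihydroxy-4-methoxy-3-methyl-5-[(2,4,6-trihydroxy-3-methylphenyl)methyl]phenyl}butan-1-one | CCCC(=O)c1c(O)c(C)c(OC)c(Cc2c(O)cc(O)c(C)c2O)c1O | intermediate
9 | butanenitrile | CCCC#N | starting material
10 | 1-{3-[(3-butanoyl-2,4-dihydroxy-6-methoxy-5-methylphenyl)methyl]-2,4,6-trihydroxy-5-methylphenyl}butan-1-iminium chloride | CCCC(=[NH2+])c1c(O)c(C)c(O)c(Cc2c(O)c(C(=O)CCC)c(O)c(C)c2OC)c1O.[Cl-] | intermediate
11 | 1-{3-[(3-butanoyl-2,4-dihydroxy-6-methoxy-5-methylphenyl)methyl]-2,4,6-trihydroxy-5-methylphenyl}butan-1-one | CCCC(=O)c1c(O)c(C)c(O)c(Cc2c(O)c(C(=O)CCC)c(O)c(C)c2OC)c1O | intermediate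
12 | 3-methylbut-2-en-1-yl acetate (prenyl acetate) | CC(=O)OCC=C(C)C | starting material
13 | (4R)-2-butanoyl-6-[(3-butanoyl-2,4-dihydroxy-6-methoxy-5-methylphenyl)methyl]-3,5-dihydroxy-4-methyl-4-(3-methylbut-2-en-1-yl)cyclohexa-2,5-dien-1-one | CCCC(=O)C1=C(O)[C@](C)(CC=C(C)C)C(O)=C(Cc2c(O)c(C(=O)CCC)c(O)c(C)c2OC)C1=O | target

**Step count and risks**

Total step count: 5. Longest linear sequence: 5 steps (1 → 3 → 4 → 8 → 11 → 13).

Steps most likely to fail:

1. Step 3 (key step). What may go wrong: protodesilylation of the enol ether by the HCl that is formed, or loss of the enol silyl group after the first acylation followed by ring closure through oxygen (lactonisation) instead of carbon. Fallback (no de novo ring construction; Mannich-base/ortho-quinone methide bridging): starting from compound 1, aminomethylation at the free ring carbon with N,N-dimethylmethyleneiminium iodide (CH2Cl2, rt) should give 1-{3-[(dimethylamino)methyl]-2,6-dihydroxy-4-methoxy-5-methylphenyl}butan-1-one F1. Heating F1 with an excess of commercial 2-methylbenzene-1,3,5-triol (1,4-dioxane, 100 °C) expels dimethylamine, and the ortho-quinone methide of ring B is captured by a free ring carbon of the triol to give compound 8, where the route is rejoined before step 4.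

2. Step 5. What may go wrong: poor facial discrimination by the catalyst, because the two flanks of C4 differ only beyond the flanking C–O groups; also competing alkylation at C6 or at oxygen, and a second prenylation. Fallback (racemic alkylation and resolution instead of asymmetric catalysis): starting from compound 11, alkylative dearomatisation with 1-bromo-3-methylbut-2-ene and NaOMe in MeOH at 0 °C should give racemic 2-butanoyl-6-[(3-butanoyl-2,4-dihydroxy-6-methoxy-5-methylphenyl)methyl]-3,5-dihydroxy-4-methyl-4-(3-methylbut-2-en-1-yl)cyclohexa-2,5-dien-1-one F2. F2 is resolved by preparative chromatography on a chiral stationary phase (the product is a vinylogous acid, so crystallisation of its salt with a single-enantiomer amine is the scalable alternative), which returns the (R)-enantiomer, compound 13.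

3. Step 4. What may go wrong: acid-induced cleavage or scrambling of the diarylmethane bridge (ipso-protonation of electron-rich ring A), imidate formation at oxygen, or incomplete hydrolysis of the ketiminium salt. Fallback (the butanoyl group is put on ring A before the bridge is made): commercial 2-methylbenzene-1,3,5-triol is acylated with butanoyl chloride and AlCl3 (nitrobenzene, rt) to 1-(2,4,6-trihydroxy-3-methylphenyl)butan-1-one F3, which has one free ring carbon. Starting from compound 1, condensation of 1 and F3 with aqueous formaldehyde (NaOH, EtOH–H2O, 0 °C → rt) forms the methylene bridge, and the mixed product, compound 11, is separated from the two symmetrical dimers; the route is rejoined before step 5.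

**Further compounds**

F1 | step 3 | 1-{3-[(dimethylamino)methyl]-2,6-dihydroxy-4-methoxy-5-methylphenyl}butan-1-one | CCCC(=O)c1c(O)c(C)c(OC)c(CN(C)C)c1O
F2 | step 5 | racemic 2-butanoyl-6-[(3-butanoyl-2,4-dihydroxy-6-methoxy-5-methylphenyl)methyl]-3,5-dihydroxy-4-methyl-4-(3-methylbut-2-en-1-yl)cyclohexa-2,5-dien-1-one | CCCC(=O)C1=C(O)C(C)(CC=C(C)C)C(O)=C(Cc2c(O)c(C(=O)CCC)c(O)c(C)c2OC)C1=O
F3 | step 4 | 1-(2,4,6-trihydroxy-3-methylphenyl)butan-1-one | CCCC(=O)c1c(O)cc(O)c(C)c1O
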